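## Retrosynthetic overview

1. Labels (stilbenoid numbering): the core is a dibenzo-fused cis-bicyclo[3.3.0]octane (C7, C8, C8', C7'; ring A = C9'–C14', ring B = C9–C14) whose central C8–C8' bond joins two carbons of like polarity; ring B also carries a trans-2,3-diaryl-dihydrobenzofuran (O on C11, C8'' on C12, stereocentres C7''/C8'').
2. Last C–C events: a twofold Friedel–Crafts closure (C7–C10' and C7'–C10) of an acyclic (8S,8'S)-1,4-diol builds both cyclopentane rings at once and relays C8/C8' to C7/C7'.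
3. C8–C8' and its two stereocentres come from an auxiliary-controlled oxidative coupling of two arylacetyl-oxazolidinone enolates (umpolung by oxidation); the two acyl groups then become the 4-methoxyphenyl ketones.
4. The dihydrobenzofuran is made first, on a still symmetric 2,6-dioxygenated arene, by Rh-catalysed donor/donor-carbene C–H insertion (sets C8'') and C7'' epimerisation; O11 and O13 therefore never have to be told apart, and the later closure at C10 is directed by the tied-back furan oxygen.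
5. Order of ring formation: dihydrofuran ring (step 4), both carbocyclic five-membered rings (step 12), then global O-demethylation (step 13).

Key step: step 12

Remark: the sense of induction of the (S)-oxazolidinone in step 8 (bond formation anti to the benzyl group of the chelated Z-enolate) is assumed from the accepted models; if it is opposite, the enantiomeric auxiliary is used with no other change.

## Route

Step 1
Reactants: 1 2-(3,5-dimethoxyphenyl)acetic acid; 2 (4S)-4-benzyl-1,3-oxazolidin-2-one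
Product: 3 (4S)-4-benzyl-3-[2-(3,5-dimethoxyphenyl)acetyl]-1,3-oxazolidin-2-one
Conditions: PivCl, Et3N, THF, −20 °C; then LiCl, 2, −20 °C → rt
Reagents that add atoms: none
Why: N-acylation of the oxazolidinone through the mixed pivalic anhydride (LiCl/Et3N protocol) is a standard imide synthesis for arylacetic acids and creates no stereocentre.

Step 2
Reactants: 4 4-bromo-2,6-difluorobenzonitrile; 5 (4-methoxyphenyl)methanol
Product: 7 4-bromo-2-methoxy-6-[(4-methoxyphenyl)methoxy]benzonitrile, via monofluoro aryl ether 6 (not isolated)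
Conditions: 5 (1.0 equiv), NaH, THF, 0 °C → rt; then NaOMe, MeOH, 50 °C
Reagents that add atoms: sodium methoxide, [Na+].[O-]C
Why: Two consecutive SNAr reactions at the fluorides ortho to the nitrile (fluoride leaves far faster than the para bromide, and the first alkoxy group slows the second substitution so that each alkoxide enters once) differentiate the two oxygens while the ring is still symmetric, so no regiochemical choice arises.

Step 3
Reactants: 7 4-bromo-2-methoxy-6-[(4-methoxyphenyl)methoxy]benzonitrile; 8 (3,5-dimethoxyphenyl)magnesium bromide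
Product: 10 hydrazone of {4-bromo-2-methoxy-6-[(4-methoxyphenyl)methoxy]phenyl}(3,5-dimethoxyphenyl)methanone, via N–H ketimine 9 (not isolated)
Conditions: 8 (2 equiv), CuBr (5 mol %), THF, 65 °C; anhydrous MeOH quench; then N2H4·H2O, AcOH (cat.), EtOH, 80 °C
Reagents that add atoms: hydrazine hydrate, NN.O
Why: Copper(I)-catalysed Grignard addition to the nitrile should give a hindered N–H ketimine that survives a methanol quench, and transimination (imine exchange) with hydrazine should deliver the N-unsubstituted hydrazone without passing through the doubly ortho-substituted ketone, which would condense poorly.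

Step 4
Reactants: 10 hydrazone of {4-bromo-2-methoxy-6-[(4-methoxyphenyl)methoxy]phenyl}(3,5-dimethoxyphenyl)methanone
Product: 13 (2S,3S)-6-bromo-3-(3,5-dimethoxyphenyl)-4-methoxy-2-(4-methoxyphenyl)-2,3-dihydro-1-benzofuran, via diaryldiazomethane 11 (not isolated), via cis-dihydrobenzofuran 12 (not isolated)
Conditions: MnO2, CH2Cl2, 0 °C; filter; chiral Rh2(PTAD)4 (1 mol %) of the sense that gives (2R,3S)-12, CH2Cl2, −20 °C → rt; then CF3CO2H, rt
Reagents that add atoms: none
Why: MnO2 dehydrogenates the hydrazone to the diaryldiazomethane, whose rhodium donor/donor carbene should undergo enantioselective 1,5-C–H insertion into the only benzylic ether CH2 (the chiral carboxylate catalyst sets C3 = C8'' and the insertion gives the cis isomer), and trifluoroacetic acid then epimerises C2 = C7'' to the more stable trans isomer by reversible heterolysis of the 4-methoxybenzylic C–O bond, which leaves C3 untouched.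

Step 5
Reactants: 13 (2S,3S)-6-bromo-3-(3,5-dimethoxyphenyl)-4-methoxy-2-(4-methoxyphenyl)-2,3-dihydro-1-benzofuran; 14 (2-ethoxy-2-oxoethyl)zinc bromide
Product: 15 ethyl 2-[(2S,3S)-3-(3,5-dimethoxyphenyl)-4-methoxy-2-(4-methoxyphenyl)-2,3-dihydro-1-benzofuran-6-yl]acetate
Conditions: 14 (1.5 equiv), Pd2(dba)3 (1 mol %), XPhos (4 mol %), THF, 50 °C
Reagents that add atoms: none
Why: Negishi-type palladium-catalysed arylation of a Reformatsky zinc enolate installs the acetate side chain on the aryl bromide under non-basic conditions that do not touch the dihydrobenzofuran stereocentres.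

Step 6
Reactants: 15 ethyl 2-[(2S,3S)-3-(3,5-dimethoxyphenyl)-4-methoxy-2-(4-methoxyphenyl)-2,3-dihydro-1-benzofuran-6-yl]acetate
Product: 16 2-[(2S,3S)-3-(3,5-dimethoxyphenyl)-4-methoxy-2-(4-methoxyphenyl)-2,3-dihydro-1-benzofuran-6-yl]acetic acid
Conditions: LiOH·H2O, THF/MeOH/H2O, rt; then 1 M HCl
Reagents that add atoms: lithium hydroxide, [Li+].[OH-]
Why: Saponification of the ethyl ester; no stereocentre lies next to an acidifying group, so none is affected.

Step 7
Reactants: 16 2-[(2S,3S)-3-(3,5-dimethoxyphenyl)-4-methoxy-2-(4-methoxyphenyl)-2,3-dihydro-1-benzofuran-6-yl]acetic acid; 2 (4S)-4-benzyl-1,3-oxazolidin-2-one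
Product: 17 (4S)-4-benzyl-3-{2-[(2S,3S)-3-(3,5-dimethoxyphenyl)-4-methoxy-2-(4-methoxyphenyl)-2,3-dihydro-1-benzofuran-6-yl]acetyl}-1,3-oxazolidin-2-one
Conditions: PivCl, Et3N, THF, −20 °C; then LiCl, 2, −20 °C → rt
Reagents that add atoms: none
Why: The same mixed-anhydride N-acylation as in step 1; it creates no stereocentre and its mild base does not affect the dihydrobenzofuran.

Step 8
Reactants: 3 (4S)-4-benzyl-3-[2-(3,5-dimethoxyphenyl)acetyl]-1,3-oxazolidin-2-one (4 equiv); 17 (4S)-4-benzyl-3-{2-[(2S,3S)-3-(3,5-dimethoxyphenyl)-4-methoxy-2-(4-methoxyphenyl)-2,3-dihydro-1-benzofuran-6-yl]acetyl}-1,3-oxazolidin-2-one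
Product: 18 (2S,3S)-1,4-bis[(4S)-4-benzyl-2-oxo-1,3-oxazolidin-3-yl]-2-(3,5-dimethoxyphenyl)-3-[(2S,3S)-3-(3,5-dimethoxyphenyl)-4-methoxy-2-(4-methoxyphenyl)-2,3-dihydro-1-benzofuran-6-yl]butane-1,4-dione
Conditions: LDA (1.05 equiv per imide), THF, −78 °C; then TiCl4 (1 equiv per enolate), −78 → −20 °C
Reagents that add atoms: none
Why: Oxidative coupling of the titanium enolates of chiral 3-(arylacetyl)oxazolidin-2-ones (one-electron oxidation by Ti(IV) and union of two like-polarity α-carbons) forms C8–C8'; each chelated Z-enolate should react on the face opposite its own 4-benzyl group to give the (8S,8'S) isomer, and the excess of cheap 3 channels 17 into the cross-product, the symmetric homodimer of 3 being removed by chromatography.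

Step 9
Reactants: 18 (2S,3S)-1,4-bis[(4S)-4-benzyl-2-oxo-1,3-oxazolidin-3-yl]-2-(3,5-dimethoxyphenyl)-3-[(2S,3S)-3-(3,5-dimethoxyphenyl)-4-methoxy-2-(4-methoxyphenyl)-2,3-dihydro-1-benzofuran-6-yl]butane-1,4-dione
Product: 19 S,S'-diethyl (2S,3S)-2-(3,5-dimethoxyphenyl)-3-[(2S,3S)-3-(3,5-dimethoxyphenyl)-4-methoxy-2-(4-methoxyphenyl)-2,3-dihydro-1-benzofuran-6-yl]butanebis(thioate)
Conditions: EtSH, n-BuLi (→ LiSEt), THF, 0 °C
Reagents that add atoms: ethanethiol (as lithium ethanethiolate), CCS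
Why: Thiolysis of N-acyloxazolidinones by lithium ethanethiolate occurs at the exocyclic carbonyl, and the thiolate is too weakly basic to epimerise the α-aryl stereocentres; the auxiliary is recovered.

Step 10
Reactants: 19 S,S'-diethyl (2S,3S)-2-(3,5-dimethoxyphenyl)-3-[(2S,3S)-3-(3,5-dimethoxyphenyl)-4-methoxy-2-(4-methoxyphenyl)-2,3-dihydro-1-benzofuran-6-yl]butanebis(thioate); 20 (4-methoxyphenyl)boronic acid
Product: 21 (2S,3S)-2-(3,5-dimethoxyphenyl)-3-[(2S,3S)-3-(3,5-dimethoxyphenyl)-4-methoxy-2-(4-methoxyphenyl)-2,3-dihydro-1-benzofuran-6-yl]-1,4-bis(4-methoxyphenyl)butane-1,4-dione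
Conditions: 20 (3 equiv), Pd2(dba)3 (5 mol %), tri(2-furyl)phosphine (20 mol %), CuTC (3 equiv), THF, 50 °C
Reagents that add atoms: none
Why: A twofold Liebeskind–Srogl coupling (Pd(0) with a Cu(I) carboxylate, neutral medium) converts both thioesters into aryl ketones without enolisation, as it does for α-chiral thioesters, so C8 and C8' should be retained.

Step 11
Reactants: 21 (2S,3S)-2-(3,5-dimethoxyphenyl)-3-[(2S,3S)-3-(3,5-dimethoxyphenyl)-4-methoxy-2-(4-methoxyphenyl)-2,3-dihydro-1-benzofuran-6-yl]-1,4-bis(4-methoxyphenyl)butane-1,4-dione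
Product: 22 (2S,3S)-2-(3,5-dimethoxyphenyl)-3-[(2S,3S)-3-(3,5-dimethoxyphenyl)-4-methoxy-2-(4-methoxyphenyl)-2,3-dihydro-1-benzofuran-6-yl]-1,4-bis(4-methoxyphenyl)butane-1,4-diol (mixture of C1/C4 epimers)
Conditions: NaBH4, CeCl3·7H2O, MeOH/THF, −40 → 0 °C
Reagents that add atoms: none
Why: Luche-type 1,2-reduction at low temperature should give the diol before the medium can epimerise the α-aryl ketones; the carbinol configurations are irrelevant because both carbons are ionised in the next step.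

Step 12
Reactants: 22 (2S,3S)-2-(3,5-dimethoxyphenyl)-3-[(2S,3S)-3-(3,5-dimethoxyphenyl)-4-methoxy-2-(4-methoxyphenyl)-2,3-dihydro-1-benzofuran-6-yl]-1,4-bis(4-methoxyphenyl)butane-1,4-diol
Product: 23 octa-O-methyl ether of the target, (7R,8R,7'R,8'R,7''S,8''S)
Conditions: BF3·OEt2 (3 equiv), CH2Cl2 (0.005 M), −78 → −30 °C
Reagents that add atoms: none
Why: BF3 ionises both secondary 4-methoxybenzylic alcohols (directly or through the 2,5-diaryltetrahydrofuran that may form first), and each cation is captured by the electron-rich ring on the neighbouring carbon, C7(+) by C10' of ring A and C7'(+) by C10 of ring B. The closest known reaction type is the twofold intramolecular Friedel–Crafts alkylation that converts 8–8'-linked bis(quinone methides) and tetraaryl-1,4-diols into the dibenzo-bicyclo[3.3.0]octane skeleton of pallidol-type dimers. Ring 1 (C7–C8–C8'–C9'–C10') and ring 2 (C7'–C8'–C8–C9–C10) each close by attack of an arene carbon on an exocyclic benzylic cation with the arene C=C bond ending inside the new five-membered ring (formally 5-endo at the arene), the usual geometry of 1-arylindane-forming Friedel–Crafts reactions. C8 and C8' are carried over from step 8, and their (S,S) relationship allows only the cis-fused bicycle; C7 and C7' are set by substrate control, each aryl group taking the convex face trans to the adjacent ring-fusion substituent, which avoids eclipsing in the transition state and is also the more stable arrangement. The step needs closure of ring 2 at C10 and not at C14: C10 lies next to the tied-back dihydrofuran oxygen and para to the C13 methoxy group, whereas C14 is shielded by the C13 methoxy methyl group, which the C12 substituent forces toward C14; ring A is symmetric. The dihydrobenzofuran C7''–O bond can ionise only reversibly back to the same trans isomer, and the low temperature together with the far more labile benzylic alcohols should keep it intact.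

Step 13
Reactants: 23 octa-O-methyl ether of the target
Product: 24 target compound CNP0154244.2, (7R,8R,7'R,8'R,7''S,8''S)
Conditions: BBr3 (20 equiv), CH2Cl2, −78 → 23 °C; then MeOH, H2O
Reagents that add atoms: none
Why: Boron tribromide cleaves all eight aryl methyl ethers (Lewis acid-assisted SN2 at methyl); the dihydrobenzofuran C–O bond can only re-close to the thermodynamic trans isomer, and no stereocentre is broken irreversibly.

## Compound list

1 | 2-(3,5-dimethoxyphenyl)acetic acid | COc1cc(CC(=O)O)cc(OC)c1 | starting material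
2 | (4S)-4-benzyl-1,3-oxazolidin-2-one | O=C1N[C@@H](Cc2ccccc2)CO1 | starting material
3 | (4S)-4-benzyl-3-[2-(3,5-dimethoxyphenyl)acetyl]-1,3-oxazolidin-2-one | COc1cc(CC(=O)N2[C@@H](Cc3ccccc3)COC2=O)cc(OC)c1 | intermediate
4 | 4-bromo-2,6-difluorobenzonitrile | N#Cc1c(F)cc(Br)cc1F | starting material
5 | (4-methoxyphenyl)methanol | COc1ccc(CO)cc1 | starting material
6 | 4-bromo-2-fluoro-6-[(4-methoxyphenyl)methoxy]benzonitrile | N#Cc1c(F)cc(Br)cc1OCc1ccc(OC)cc1 | intermediate
7 | 4-bromo-2-methoxy-6-[(4-methoxyphenyl)methoxy]benzonitrile | N#Cc1c(OC)cc(Br)cc1OCc1ccc(OC)cc1 | intermediate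
8 | (3,5-dimethoxyphenyl)magnesium bromide (solution in THF) | COc1cc([Mg]Br)cc(OC)c1 | starting material
9 | {4-bromo-2-methoxy-6-[(4-methoxyphenyl)methoxy]phenyl}(3,5-dimethoxyphenyl)methanimine | N=C(c1cc(OC)cc(OC)c1)c1c(OC)cc(Br)cc1OCc1ccc(OC)cc1 | intermediate
10 | hydrazone of {4-bromo-2-methoxy-6-[(4-methoxyphenyl)methoxy]phenyl}(3,5-dimethoxyphenyl)methanone | NN=C(c1cc(OC)cc(OC)c1)c1c(OC)cc(Br)cc1OCc1ccc(OC)cc1 | intermediate
11 | {4-bromo-2-methoxy-6-[(4-methoxyphenyl)methoxy]phenyl}(3,5-dimethoxyphenyl)diazomethane | [N-]=[N+]=C(c1cc(OC)cc(OC)c1)c1c(OC)cc(Br)cc1OCc1ccc(OC)cc1 | intermediate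
12 | (2R,3S)-6-bromo-3-(3,5-dimethoxyphenyl)-4-methoxy-2-(4-methoxyphenyl)-2,3-dihydro-1-benzofuran (cis) | COc1cc(Br)cc2O[C@@H](c3ccc(OC)cc3)[C@@H](c3cc(OC)cc(OC)c3)c12 | intermediate
13 | (2S,3S)-6-bromo-3-(3,5-dimethoxyphenyl)-4-methoxy-2-(4-methoxyphenyl)-2,3-dihydro-1-benzofuran (trans) | COc1cc(Br)cc2O[C@H](c3ccc(OC)cc3)[C@@H](c3cc(OC)cc(OC)c3)c12 | intermediate
14 | (2-ethoxy-2-oxoethyl)zinc bromide (solution in THF) | CCOC(=O)C[Zn]Br | starting material
15 | ethyl 2-[(2S,3S)-3-(3,5-dimethoxyphenyl)-4-methoxy-2-(4-methoxyphenyl)-2,3-dihydro-1-benzofuran-6-yl]acetate | COc1cc(CC(=O)OCC)cc2O[C@H](c3ccc(OC)cc3)[C@@H](c3cc(OC)cc(OC)c3)c12 | intermediate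
16 | 2-[(2S,3S)-3-(3,5-dimethoxyphenyl)-4-methoxy-2-(4-methoxyphenyl)-2,3-dihydro-1-benzofuran-6-yl]acetic acid | COc1cc(CC(=O)O)cc2O[C@H](c3ccc(OC)cc3)[C@@H](c3cc(OC)cc(OC)c3)c12 | intermediate
17 | (4S)-4-benzyl-3-{2-[(2S,3S)-3-(3,5-dimethoxyphenyl)-4-methoxy-2-(4-methoxyphenyl)-2,3-dihydro-1-benzofuran-6-yl]acetyl}-1,3-oxazolidin-2-one | COc1cc(CC(=O)N3[C@@H](Cc4ccccc4)COC3=O)cc2O[C@H](c3ccc(OC)cc3)[C@@H](c3cc(OC)cc(OC)c3)c12 | intermediate
18 | (2S,3S)-1,4-bis[(4S)-4-benzyl-2-oxo-1,3-oxazolidin-3-yl]-2-(3,5-dimethoxyphenyl)-3-[(2S,3S)-3-(3,5-dimethoxyphenyl)-4-methoxy-2-(4-methoxyphenyl)-2,3-dihydro-1-benzofuran-6-yl]butane-1,4-dione | O=C(N1[C@@H](Cc2ccccc2)COC1=O)[C@H](c1cc(OC)cc(OC)c1)[C@@H](c1cc(OC)c2c(c1)O[C@H](c1ccc(OC)cc1)[C@H]2c1cc(OC)cc(OC)c1)C(=O)N1[C@@H](Cc2ccccc2)COC1=O | intermediate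
19 | S,S'-diethyl (2S,3S)-2-(3,5-dimethoxyphenyl)-3-[(2S,3S)-3-(3,5-dimethoxyphenyl)-4-methoxy-2-(4-methoxyphenyl)-2,3-dihydro-1-benzofuran-6-yl]butanebis(thioate) | CCSC(=O)[C@H](c1cc(OC)cc(OC)c1)[C@@H](c1cc(OC)c2c(c1)O[C@H](c1ccc(OC)cc1)[C@H]2c1cc(OC)cc(OC)c1)C(=O)SCC | intermediate
20 | (4-methoxyphenyl)boronic acid | COc1ccc(B(O)O)cc1 | starting material
21 | (2S,3S)-2-(3,5-dimethoxyphenyl)-3-[(2S,3S)-3-(3,5-dimethoxyphenyl)-4-methoxy-2-(4-methoxyphenyl)-2,3-dihydro-1-benzofuran-6-yl]-1,4-bis(4-methoxyphenyl)butane-1,4-dione | COc1ccc(C(=O)[C@H](c2cc(OC)cc(OC)c2)[C@@H](c2cc(OC)c3c(c2)O[C@H](c2ccc(OC)cc2)[C@H]3c2cc(OC)cc(OC)c2)C(=O)c2ccc(OC)cc2)cc1 | intermediate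
22 | (2S,3S)-2-(3,5-dimethoxyphenyl)-3-[(2S,3S)-3-(3,5-dimethoxyphenyl)-4-methoxy-2-(4-methoxyphenyl)-2,3-dihydro-1-benzofuran-6-yl]-1,4-bis(4-methoxyphenyl)butane-1,4-diol (C1/C4 epimer mixture) | COc1ccc(C(O)[C@H](c2cc(OC)cc(OC)c2)[C@@H](c2cc(OC)c3c(c2)O[C@H](c2ccc(OC)cc2)[C@H]3c2cc(OC)cc(OC)c2)C(O)c2ccc(OC)cc2)cc1 | intermediate
23 | octa-O-methyl ether of the target, (7R,8R,7'R,8'R,7''S,8''S) | COc1ccc([C@@H]2c3c(OC)cc(OC)cc3[C@H]3[C@H](c4ccc(OC)cc4)c4c(cc(OC)c5c4O[C@H](c4ccc(OC)cc4)[C@H]5c4cc(OC)cc(OC)c4)[C@@H]23)cc1 | intermediate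
24 | CNP0154244.2, (7R,8R,7'R,8'R,7''S,8''S)-configured resveratrol trimer | Oc1ccc([C@@H]2c3c(O)cc(O)cc3[C@H]3[C@H](c4ccc(O)cc4)c4c(cc(O)c5c4O[C@H](c4ccc(O)cc4)[C@H]5c4cc(O)cc(O)c4)[C@@H]23)cc1 | target

## Step count and risks

Total step count: 13. Longest linear sequence: 12 (steps 2–13, from 4 to 24).

Step 8 (oxidative enolate cross-coupling). What may go wrong: the two enolates pair statistically, so much of the valuable imide 17 may be lost to homo-coupling or simple proton return; the titanium Lewis acid may open the dihydrobenzofuran; the facial control of one enolate may be eroded. The fallback is a cross-selective coupling of two different enolate classes. It sets out from bromide 13 and imide 3. Palladium-catalysed α-arylation of 4'-methoxyacetophenone with 13 (Pd2(dba)3, Xantphos, NaOtBu, toluene, 80 °C) would give 2-[(2S,3S)-3-(3,5-dimethoxyphenyl)-4-methoxy-2-(4-methoxyphenyl)-2,3-dihydro-1-benzofuran-6-yl]-1-(4-methoxyphenyl)ethanone F1. Oxidative heterocoupling of the lithium enolates of F1 and 3 (LDA, THF, −78 °C; Fe(acac)3) would give the keto-imide F2, in which C8' is set by the auxiliary and the C8 epimer is removed by chromatography. Thiolysis with LiSEt would give the keto-thioester F3, and a single Liebeskind–Srogl coupling with 20 comes back to the route at diketone 21.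

Step 12 (twofold Friedel–Crafts closure). What may go wrong: proton loss from the open-chain benzylic cations before ring closure (stilbene formation that scrambles C8/C8'), competing heterolysis of the dihydrobenzofuran C–O bond, or attack of ring B through C14. The fallback reverses the bond order, so that the rings are closed by acylation and the anisyl groups enter last. It sets out from bis-imide 18. Cleavage with LiOH/H2O2 would give (2S,3S)-2-(3,5-dimethoxyphenyl)-3-[(2S,3S)-dihydrobenzofuran-6-yl]butanedioic acid F4. Oxalyl chloride with catalytic DMF would give the bis(acid chloride) F5, which is not isolated. SnCl4 (CH2Cl2, −78 → 0 °C) should then effect a twofold Friedel–Crafts acylation to the cis-fused 7,7'-dione F6, in which C8 and C8' are locked by the ring fusion. NaBH4 would give the 7,7'-diol F7. BF3·OEt2 in anisole/CH2Cl2 would ionise the doubly benzylic alcohols, and para attack of anisole from the convex face comes back to the route at 23.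

Step 3 (nitrile addition and hydrazone formation). What may go wrong: the aryl Grignard reagent may not reach the nitrile carbon between two ortho alkoxy groups, or may displace one of them, or the hindered ketimine may not exchange with hydrazine. The fallback builds the diaryl carbon at the aldehyde oxidation level and reaches the hydrazone through a thioketone. It sets out from nitrile 7. DIBAL-H (toluene, −78 °C; aqueous acid) would give 4-bromo-2-methoxy-6-[(4-methoxyphenyl)methoxy]benzaldehyde F8. Addition of 8 (THF, 0 °C) would give the diarylmethanol F9, and Dess–Martin periodinane the diaryl ketone F10. Lawesson's reagent (toluene, 90 °C) would give the thioketone F11, which should condense with hydrazine hydrate at room temperature and so come back to the route at hydrazone 10.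

Further compounds

F1 | step 8 | 2-[(2S,3S)-3-(3,5-dimethoxyphenyl)-4-methoxy-2-(4-methoxyphenyl)-2,3-dihydro-1-benzofuran-6-yl]-1-(4-methoxyphenyl)ethanone | COc1ccc(C(=O)Cc2cc(OC)c3c(c2)O[C@H](c2ccc(OC)cc2)[C@H]3c2cc(OC)cc(OC)c2)cc1
F2 | step 8 | (4S)-4-benzyl-3-{(2S,3S)-2-(3,5-dimethoxyphenyl)-3-[(2S,3S)-3-(3,5-dimethoxyphenyl)-4-methoxy-2-(4-methoxyphenyl)-2,3-dihydro-1-benzofuran-6-yl]-4-(4-methoxyphenyl)-4-oxobutanoyl}-1,3-oxazolidin-2-one | O=C(N1[C@@H](Cc2ccccc2)COC1=O)[C@H](c1cc(OC)cc(OC)c1)[C@@H](c1cc(OC)c2c(c1)O[C@H](c1ccc(OC)cc1)[C@H]2c1cc(OC)cc(OC)c1)C(=O)c1ccc(OC)cc1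
F3 | step 8 | S-ethyl (2S,3S)-2-(3,5-dimethoxyphenyl)-3-[(2S,3S)-3-(3,5-dimethoxyphenyl)-4-methoxy-2-(4-methoxyphenyl)-2,3-dihydro-1-benzofuran-6-yl]-4-(4-methoxyphenyl)-4-oxobutanethioate | CCSC(=O)[C@H](c1cc(OC)cc(OC)c1)[C@@H](c1cc(OC)c2c(c1)O[C@H](c1ccc(OC)cc1)[C@H]2c1cc(OC)cc(OC)c1)C(=O)c1ccc(OC)cc1
F4 | step 12 | (2S,3S)-2-(3,5-dimethoxyphenyl)-3-[(2S,3S)-3-(3,5-dimethoxyphenyl)-4-methoxy-2-(4-methoxyphenyl)-2,3-dihydro-1-benzofuran-6-yl]butanedioic acid | OC(=O)[C@H](c1cc(OC)cc(OC)c1)[C@@H](c1cc(OC)c2c(c1)O[C@H](c1ccc(OC)cc1)[C@H]2c1cc(OC)cc(OC)c1)C(=O)O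
F5 | step 12 | (2S,3S)-2-(3,5-dimethoxyphenyl)-3-[(2S,3S)-3-(3,5-dimethoxyphenyl)-4-methoxy-2-(4-methoxyphenyl)-2,3-dihydro-1-benzofuran-6-yl]butanedioyl dichloride | ClC(=O)[C@H](c1cc(OC)cc(OC)c1)[C@@H](c1cc(OC)c2c(c1)O[C@H](c1ccc(OC)cc1)[C@H]2c1cc(OC)cc(OC)c1)C(Cl)=O
F6 | step 12 | cis-fused 7,7'-dione corresponding to 23 (both CH(4-methoxyphenyl) groups replaced by C=O, ring-fusion hydrogens as in 23) | O=C1c2c(OC)cc(OC)cc2[C@H]2C(=O)c3c(cc(OC)c4c3O[C@H](c3ccc(OC)cc3)[C@H]4c3cc(OC)cc(OC)c3)[C@@H]12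
F7 | step 12 | cis-fused 7,7'-diol corresponding to F6 (carbinol epimer mixture) | OC1c2c(OC)cc(OC)cc2[C@H]2C(O)c3c(cc(OC)c4c3O[C@H](c3ccc(OC)cc3)[C@H]4c3cc(OC)cc(OC)c3)[C@@H]12
F8 | step 3 | 4-bromo-2-methoxy-6-[(4-methoxyphenyl)methoxy]benzaldehyde | O=Cc1c(OC)cc(Br)cc1OCc1ccc(OC)cc1
F9 | step 3 | {4-bromo-2-methoxy-6-[(4-methoxyphenyl)methoxy]phenyl}(3,5-dimethoxyphenyl)methanol | OC(c1cc(OC)cc(OC)c1)c1c(OC)cc(Br)cc1OCc1ccc(OC)cc1
F10 | step 3 | {4-bromo-2-methoxy-6-[(4-methoxyphenyl)methoxy]phenyl}(3,5-dimethoxyphenyl)methanone | O=C(c1cc(OC)cc(OC)c1)c1c(OC)cc(Br)cc1OCc1ccc(OC)cc1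
F11 | step 3 | {4-bromo-2-methoxy-6-[(4-methoxyphenyl)methoxy]phenyl}(3,5-dimethoxyphenyl)methanethione | S=C(c1cc(OC)cc(OC)c1)c1c(OC)cc(Br)cc1OCc1ccc(OC)cc1
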